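The vessel was closed, stirred and isothermal at constant volume. The new flasks share charge and time and differ in temperature.

| flask | starting material | temperature | remark | time |
|---|---|---|---|---|
| Friday's | 0.30 M | 55 °C | run made earlier |  |
| elm | 0.20 M | 55 °C |  | 3.0 h |
| cedar | 0.20 M | 5 °C |  | 3.0 h |
| ash | 0.20 M | 30 °C |  | 3.0 h |
| maple | 0.20 M | −20 °C |  | 3.0 h |

- Friday's (time / min: intermediate A / %, target / %, starting material / %): 2.50: 0.9, 12.3, 0; 6.00: 0, 5.9, 0; 12.0: 0.4, 0, 0; 20.0: 0.8, 0, 0

(standard deviation of a reading: 1 percentage point)

- the flask that comes out highest in amount of intermediate A, in percent of the starting material charged, or "all alike" when all lie within 1.5 percentage points (elm / cedar / ash / maple / all alike)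
- intermediate A at the end, in percent of the starting material charged, elm
- intermediate A at the end, in percent of the starting material charged, cedar
- intermediate A at the end, in percent of the starting material charged, ash
- intermediate A at the end, in percent of the starting material charged, maple

- the earlier runs were read with a standard deviation of 1 percentage point
- the earlier runs do not show what temperature does; that part of a forecast is a guess

1. Friday's first sample, at 2.50 min, read starting material 0%, intermediate A 0.9% and target 12.3%. So the readings left 86.8% of the charge in species I did not read.

2. I followed one molecule of starting material. A rate constant k gives its chance of reacting per unit time, and in Friday's run at 55 °C the reading says that molecule had left starting material before the first sample. Intermediate A read 0.9%, under the scatter of 1 percentage point, so any peak of intermediate A lay earlier, in a stretch Friday's readings do not show.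

3. I assumed first-order steps, so that percentages do not depend on the charge, and one common factor f by which cooling slows each k. A flask at time t then stands where Friday's stood at t/f, which I call its Friday clock. The blind factor F is the slowing at which the asked time fits before Friday's first sample, F = 72.0. With f above F, a flask ends in the unseen stretch; with f below F, it ends past Friday's first sample.

4. The forecast gave 0% for elm, 0.5% for cedar, 0.2% for ash and 1.2% for maple, and called the contest all alike. For maple it reckoned that “rates may drop about a thousandfold”.

5. I took that factor as my guess and spread it evenly over the equal temperature steps, a factor 10 per step. Ash then ended at 18.0 min on the Friday clock, past the first sample, so I expected a reading near zero, as in elm. On the same guess cedar ended at 1.80 min and maple at 0.180 min, both before it. Here I parted from the forecast: I gave no number for these two flasks, but I did not expect all alike, and they were the ones to watch.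

    target → over-reaction product (k = 0.00190 min⁻¹, Ea = 100 kJ mol⁻¹)
    intermediate A → intermediate B (k = 0.00810 min⁻¹, Ea = 80.0 kJ mol⁻¹)
    starting material → intermediate A (k = 0.100 min⁻¹, Ea = 82.0 kJ mol⁻¹)
    intermediate B → target (k = 9.60 × 10⁻⁴ min⁻¹, Ea = 85.0 kJ mol⁻¹)
    (constants at 5 °C)

Maple came out highest at 40.8%, above cedar's 25.3% and elm's 0%, and it still held 58.1% starting material at the end. The making of intermediate A from starting material speeds up by a factor of 7400 from the coldest to the hottest flask, beyond F, which puts maple's end at 0.0244 min on the Friday clock of that step. Ash reached 70 percent conversion in 0.647 min, against 0.0542 min for that step in elm, a slowing of that step by 11.9, below F, and ash held 0%.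

The runs are calculated with made-up constants; scatter was added.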